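**Retrosynthetic overview**

1. Locants: ring B (cycloheptenone) C1(=O)–C2(Me)=C3–C4(Me)2–C5H–C6H–C7H2; ring A (cyclopentane) C5–C8–C9–C10(Me)(OH)–C6; linker C3–C11–C12–C13; ring C (cyclohexane) C13–C14(Me)–C15–C16–C17–C18(Me)(OH); ring D (oxepane) C14–C19–C20–C21(OH)–C22(Me)2–O–C15.
2. Last disconnection C3–C11: the alkyllithium of fragment 1 (rings C/D, C12–C11–I) adds to the C3 ketone of fragment 2 (rings A/B with the enone transposed: C3=O, C1=C2). An oxidative 1,3-transposition then moves the oxygen to C1 and the alkene to C2=C3.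
3. Ring B is closed on a preformed ring A by a rhodium-carbenoid cyclopropanation/Cope (4+3) sequence that forms C1–C2 and C4–C5 in one operation. Enabling feature: C2–C3–C4 of ring B is a 2-oxy-allyl unit that ends in the gem-dimethyl carbon C4 (a siloxy-vinyl diazoacetate; the ester on C2 is a removable activator and the oxygen sits on C3), and C1–C7–C6–C5 is a vinyl group on a ring A alkene (a ketal-protected 2-vinylcyclopentenone).
4. After ring closure: C6 by hydrogenation (cis fusion), C2 methyl by alkylation/decarboxylation, C10 carbinol by methylenation/hydration, C1=C2 by Saegusa–Ito oxidation.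
5. Fragment 1: rings D and then C are formed in one epoxonium cascade from an acyclic all-(R) diepoxy enol silane; C18 is set by equatorial MeMgBr addition.

Key step: step 6

Assumption: Rh2(R-PTAD)4 is taken to be the catalyst enantiomer that gives the cis-divinylcyclopropane intermediate of step 6 as drawn (sense inferred by analogy with related vinylcarbenoid cyclopropanations); if the sense is the opposite, Rh2(S-PTAD)4 is used and nothing else changes.

**Fragment 2 (rings A/B)**

Step 1
Reactants: 1 2-bromocyclopent-2-en-1-one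
Product: 2 6-bromo-1,4-dioxaspiro[4.4]non-6-ene
Conditions: ethylene glycol, p-TsOH (cat.), benzene, reflux, Dean–Stark
Reagents that add atoms: ethylene glycol OCCO
Why: Acid-catalysed ketalisation with azeotropic removal of water masks the future C10 as an achiral dioxolane, the bromine-bearing carbon staying sp2.

Step 2
Reactants: 2 6-bromo-1,4-dioxaspiro[4.4]non-6-ene
Product: 3 6-ethenyl-1,4-dioxaspiro[4.4]non-6-ene
Conditions: tributyl(vinyl)stannane, Pd(PPh3)4 (cat.), toluene, 100 °C
Reagents that add atoms: tributyl(vinyl)stannane C=C[Sn](CCCC)(CCCC)CCCC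
Why: Stille coupling (oxidative addition of zerovalent palladium into the vinyl C–Br bond, transmetalation from tin, reductive elimination) installs C7=C1 as the vinyl group of the diene.

Step 3
Reactants: 4 methyl 4-methyl-3-oxopentanoate
Product: 5 benzyl 4-methyl-3-oxopentanoate
Conditions: BnOH, DMAP (cat.), toluene, reflux, removal of MeOH
Reagents that add atoms: benzyl alcohol OCc1ccccc1
Why: DMAP-catalysed transesterification of a β-keto ester, driven by removal of methanol, gives the benzyl ester that is later removed by hydrogenolysis.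

Step 4
Reactants: 5 benzyl 4-methyl-3-oxopentanoate
Product: 6 benzyl 2-diazo-4-methyl-3-oxopentanoate
Conditions: 4-acetamidobenzenesulfonyl azide, Et3N, MeCN, 0 °C → rt
Reagents that add atoms: 4-acetamidobenzenesulfonyl azide CC(=O)Nc1ccc(cc1)S(=O)(=O)N=[N+]=[N-]
Why: Regitz diazo transfer to the active methylene carbon (the future C2).

Step 5
Reactants: 6 benzyl 2-diazo-4-methyl-3-oxopentanoate
Product: 7 benzyl 3-(tert-butyldimethylsilyloxy)-2-diazo-4-methylpent-3-enoate
Conditions: TBSOTf, Et3N, CH2Cl2, 0 °C → rt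
Reagents that add atoms: tert-butyldimethylsilyl trifluoromethanesulfonate CC(C)(C)[Si](C)(C)OS(=O)(=O)C(F)(F)F
Why: Soft enolisation and O-silylation at the only enolisable position (the isopropyl methine) give the fully substituted siloxy-vinyldiazoacetate, in which C4 already carries both methyl groups.

Step 6
Reactants: 3 6-ethenyl-1,4-dioxaspiro[4.4]non-6-ene; 7 benzyl 3-(tert-butyldimethylsilyloxy)-2-diazo-4-methylpent-3-enoate
Product: 9 benzyl (5S)-3-(tert-butyldimethylsilyloxy)-10,10-(ethylenedioxy)-4,4-dimethylbicyclo[5.3.0]deca-2,6-diene-2-carboxylate (target locants), via cis-divinylcyclopropane 8 (not isolated)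
Conditions: Rh2(R-PTAD)4 [dirhodium tetrakis((R)-(1-adamantyl)(N-phthalimido)acetate)] (1 mol %), 3 in excess, hexanes, −25 °C → rt, slow addition of 7; then toluene, 100 °C
Reagents that add atoms: none
Why: Rh2(R-PTAD)4 converts 7 into a donor/acceptor rhodium vinylcarbenoid that cyclopropanates the monosubstituted C1=C7 double bond of 3 (forming C1–C2 and the temporary C2–C7 bond; three-membered ring closed by a concerted asynchronous [2+1] addition) to give cis-divinylcyclopropane 8, which then undergoes a [3,3] divinylcyclopropane–cycloheptadiene (Cope) rearrangement through the boat transition state, forming C4–C5, breaking C2–C7 and so closing ring B in a formal (4+3) cycloaddition. The closest known reaction type is the dirhodium-catalysed tandem cyclopropanation/Cope rearrangement of 3-siloxy-2-diazobut-3-enoates with 1,3-dienes. The only new stereocentre that survives, C5, is controlled by the chiral carboxylate ligands, which select the face of C1=C7 in the cyclopropanation (C7 of 8), and by the stereospecific boat Cope step that relays C7 to C5. Site selectivity (terminal vinyl group rather than the trisubstituted ring alkene next to the ketal) and cis-divinyl diastereoselectivity (ester trans to the cyclopentenyl group) are the normal preferences of donor/acceptor carbenoids. The regiochemistry of ring B cannot vary, because the carbenoid carbon C2 must bond to the diene terminus it cyclopropanates and the gem-dimethyl terminus C4 can then only reach C5. One methyl group of the C4 terminus must turn inward in the boat, which slows the Cope step and is why the mixture is heated after the cyclopropanation; the ring A carbon C5 carries only hydrogen on its inward side.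

Step 7
Reactants: 9 benzyl (5S)-3-(tert-butyldimethylsilyloxy)-10,10-(ethylenedioxy)-4,4-dimethylbicyclo[5.3.0]deca-2,6-diene-2-carboxylate
Product: 10 benzyl (5S)-4,4-dimethyl-3,10-dioxobicyclo[5.3.0]dec-6-ene-2-carboxylate (C2 epimers/enol)
Conditions: 1 M HCl, THF, rt
Reagents that add atoms: water O
Why: Acid hydrolysis cleaves the silyl enol ether (to the C3 ketone of a β-keto ester) and the allylic dioxolane (to the C10 enone); C5 is not enolisable and keeps its configuration.

Step 8
Reactants: 10 benzyl (5S)-4,4-dimethyl-3,10-dioxobicyclo[5.3.0]dec-6-ene-2-carboxylate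
Product: 11 benzyl (5S)-2,4,4-trimethyl-3,10-dioxobicyclo[5.3.0]dec-6-ene-2-carboxylate (C2 epimers)
Conditions: MeI, K2CO3, acetone, 50 °C
Reagents that add atoms: iodomethane CI
Why: C-alkylation of the β-keto ester enolate installs the C2 methyl group; the configuration at C2 is irrelevant because C2 later becomes sp2.

Step 9
Reactants: 11 benzyl (5S)-2,4,4-trimethyl-3,10-dioxobicyclo[5.3.0]dec-6-ene-2-carboxylate
Product: 13 (5R,6R)-2,4,4-trimethylbicyclo[5.3.0]decane-3,10-dione (cis-fused; C2 epimers), via β-keto acid 12 (not isolated)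
Conditions: H2 (1 atm), 10% Pd/C, EtOAc, rt; filter; toluene, 80 °C
Reagents that add atoms: none
Why: Heterogeneous hydrogenation adds H2 to C6=C7 from the face opposite C4 (the C4–C3–C2 arc of ring B covers the other face), setting H-6 cis to H-5; the benzyl ester is hydrogenolysed in the same operation and β-keto acid 12 decarboxylates on warming.

Step 10
Reactants: 13 (5R,6R)-2,4,4-trimethylbicyclo[5.3.0]decane-3,10-dione
Product: 14 (5R,6R)-2,4,4-trimethyl-10-methylidenebicyclo[5.3.0]decan-3-one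
Conditions: Zn, CH2Br2, TiCl4, THF/CH2Cl2, 0 °C → rt
Reagents that add atoms: dibromomethane BrCBr
Why: Takai–Lombardo methylenation is non-basic, so the epimerisable C6 centre is untouched, and it reacts only at the unhindered C10 cyclopentanone, not at the C3 ketone flanked by C4(Me)2 and C2H(Me).

Step 11
Reactants: 14 (5R,6R)-2,4,4-trimethyl-10-methylidenebicyclo[5.3.0]decan-3-one
Product: 15 (5R,6R,10R)-10-hydroxy-2,4,4,10-tetramethylbicyclo[5.3.0]decan-3-one
Conditions: Co(acac)2 (cat.), PhSiH3, O2 (1 atm), THF, rt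
Reagents that add atoms: dioxygen O=O
Why: Mukaiyama hydration (hydrogen-atom transfer from a cobalt hydride to the 1,1-disubstituted alkene, O2 capture of the tertiary C10 radical, reduction of the peroxide) should deliver oxygen on the convex face of the cis-fused bicycle, anti to C7 on C6, placing the OH cis to H-5/H-6 as the target requires.

Step 12
Reactants: 15 (5R,6R,10R)-10-hydroxy-2,4,4,10-tetramethylbicyclo[5.3.0]decan-3-one
Product: 16 (5R,6R,10R)-2,4,4,10-tetramethyl-3,10-bis(triethylsilyloxy)bicyclo[5.3.0]dec-2-ene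
Conditions: TESOTf, Et3N, CH2Cl2, 0 °C → rt
Reagents that add atoms: triethylsilyl trifluoromethanesulfonate CC[Si](CC)(CC)OS(=O)(=O)C(F)(F)F
Why: Silylation of the tertiary alcohol and soft enolisation of the C3 ketone toward C2 (its only α-CH, C4 being quaternary) give the silyl ether and the regiodefined silyl enol ether in one operation.

Step 13
Reactants: 16 (5R,6R,10R)-2,4,4,10-tetramethyl-3,10-bis(triethylsilyloxy)bicyclo[5.3.0]dec-2-ene
Product: 17 (5R,6R,10R)-2,4,4,10-tetramethyl-10-(triethylsilyloxy)bicyclo[5.3.0]dec-1-en-3-one (fragment 2)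
Conditions: Pd(OAc)2 (1.1 equiv), MeCN, rt → 40 °C
Reagents that add atoms: none
Why: Saegusa–Ito oxidation: the divalent palladium enolate at C2 undergoes β-hydride elimination toward C1 to give the endocyclic conjugated 2-methyl enone.

**Fragment 1 (rings C/D)**

Step 14
Reactants: 18 dimethyl (2-oxopropyl)phosphonate; 19 geranyl bromide
Product: 21 dimethyl [(5E)-6,10-dimethyl-2-oxoundeca-5,9-dien-1-yl]phosphonate, via phosphonate dianion 20 (not isolated)
Conditions: NaH, THF, 0 °C; n-BuLi; then 19, 0 °C → rt; aq. NH4Cl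
Reagents that add atoms: none
Why: Alkylation of the β-ketophosphonate dianion at its more basic terminal carbon by SN2 displacement of the allylic bromide, with retention of the E alkene.

Step 15
Reactants: 21 dimethyl [(5E)-6,10-dimethyl-2-oxoundeca-5,9-dien-1-yl]phosphonate; 22 (benzyloxy)acetaldehyde
Product: 23 (2E,7E)-1-(benzyloxy)-8,12-dimethyltrideca-2,7,11-trien-4-one
Conditions: LiCl, i-Pr2NEt, MeCN, rt
Reagents that add atoms: none
Why: Horner–Wadsworth–Emmons olefination under mild LiCl/amine conditions gives the (E)-enone; the aldehyde carbon becomes C12 and its CH2O carbon C11.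

Step 16
Reactants: 23 (2E,7E)-1-(benzyloxy)-8,12-dimethyltrideca-2,7,11-trien-4-one
Product: 24 (2E)-1-(benzyloxy)-6-[(2R,3R)-3-{2-[(2R)-3,3-dimethyloxiran-2-yl]ethyl}-3-methyloxiran-2-yl]hex-2-en-4-one
Conditions: D-fructose-derived ketone catalyst (1,2:4,5-di-O-isopropylidene-β-D-erythro-2,3-hexodiulo-2,6-pyranose, 30 mol %), Oxone, K2CO3, Bu4NHSO4, MeCN/dimethoxymethane/aqueous buffer (pH 10.5), 0 °C
Reagents that add atoms: potassium peroxymonosulfate (Oxone) OOS(=O)(=O)[O-].[K+]
Why: Shi epoxidation: the chiral dioxirane epoxidises the two electron-rich trisubstituted alkenes through the spiro transition state (the (R,R) sense for E-trisubstituted olefins) and leaves the electron-poor enone alkene, setting C21, C15 and C14 (C14 in the configuration that is inverted in step 18).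

Step 17
Reactants: 24 (2E)-1-(benzyloxy)-6-[(2R,3R)-3-{2-[(2R)-3,3-dimethyloxiran-2-yl]ethyl}-3-methyloxiran-2-yl]hex-2-en-4-one
Product: 25 triethyl{[(3Z)-1-(benzyloxy)-6-[(2R,3R)-3-{2-[(2R)-3,3-dimethyloxiran-2-yl]ethyl}-3-methyloxiran-2-yl]hex-3-en-4-yl]oxy}silane
Conditions: Et3SiH, RhCl(PPh3)3 (cat.), benzene, 50 °C
Reagents that add atoms: triethylsilane CC[SiH](CC)CC
Why: Rhodium-catalysed 1,4-hydrosilylation of the enone gives the regiodefined (Z)-silyl enol ether (silicon to oxygen, hydride to C12), which fixes C13 as the nucleophilic carbon; the epoxides are inert.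

Step 18
Reactants: 25 triethyl{[(3Z)-1-(benzyloxy)-6-[(2R,3R)-3-{2-[(2R)-3,3-dimethyloxiran-2-yl]ethyl}-3-methyloxiran-2-yl]hex-3-en-4-yl]oxy}silane
Product: 26 (3R,5aR,6R,9aR)-6-[2-(benzyloxy)ethyl]-2,2,5a-trimethyl-3-(triethylsilyloxy)octahydro-1-benzoxepin-7(2H)-one
Conditions: TESOTf (1.1 equiv), 2,6-di-tert-butyl-4-methylpyridine, CH2Cl2, −78 °C; aq. NaHCO3
Reagents that add atoms: triethylsilyl trifluoromethanesulfonate CC[Si](CC)(CC)OS(=O)(=O)C(F)(F)F
Why: Lewis-acid-triggered epoxide-opening cascade with enol silane termination (tandem oxa-/carbacyclisation): the silyl triflate activates the terminal gem-dimethyl epoxide, the neighbouring epoxide oxygen opens it at the tertiary carbon C22 (ring D, bicyclic epoxonium ion), and C13 of the (Z)-enol silane opens the epoxonium ion at the tertiary carbon C14 with inversion through a chair transition state (ring C), so that C21 and C15 keep the epoxide configurations, the C14/C15 fusion is trans and the C13 side chain is equatorial (also the thermodynamic position α to the ketone).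

Step 19
Reactants: 26 (3R,5aR,6R,9aR)-6-[2-(benzyloxy)ethyl]-2,2,5a-trimethyl-3-(triethylsilyloxy)octahydro-1-benzoxepin-7(2H)-one
Product: 27 (3R,5aR,6R,7S,9aR)-6-[2-(benzyloxy)ethyl]-2,2,5a,7-tetramethyl-3-(triethylsilyloxy)decahydro-1-benzoxepin-7-ol
Conditions: MeMgBr, THF, −78 → 0 °C; aq. NH4Cl
Reagents that add atoms: methylmagnesium bromide C[Mg]Br
Why: Grignard 1,2-addition from the equatorial direction (the axial trajectory is blocked by the syn-axial C14 methyl group) gives the axial C18 hydroxyl and equatorial methyl group of the target.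

Step 20
Reactants: 27 (3R,5aR,6R,7S,9aR)-6-[2-(benzyloxy)ethyl]-2,2,5a,7-tetramethyl-3-(triethylsilyloxy)decahydro-1-benzoxepin-7-ol
Product: 28 (3R,5aR,6R,7S,9aR)-6-[2-(benzyloxy)ethyl]-2,2,5a,7-tetramethyl-3,7-bis(triethylsilyloxy)decahydro-1-benzoxepine
Conditions: TESOTf, 2,6-lutidine, CH2Cl2, 0 °C
Reagents that add atoms: triethylsilyl trifluoromethanesulfonate CC[Si](CC)(CC)OS(=O)(=O)C(F)(F)F
Why: Silylation of the tertiary alcohol with the reactive silyl triflate protects it against the alkyllithium chemistry of step 23.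

Step 21
Reactants: 28 (3R,5aR,6R,7S,9aR)-6-[2-(benzyloxy)ethyl]-2,2,5a,7-tetramethyl-3,7-bis(triethylsilyloxy)decahydro-1-benzoxepine
Product: 29 2-[(3R,5aR,6R,7S,9aR)-2,2,5a,7-tetramethyl-3,7-bis(triethylsilyloxy)decahydro-1-benzoxepin-6-yl]ethan-1-ol
Conditions: H2 (1 atm), 10% Pd/C, EtOAc, rt
Reagents that add atoms: none
Why: Hydrogenolysis of the benzyl ether under neutral conditions in ethyl acetate leaves the silyl ethers intact.

Step 22
Reactants: 29 2-[(3R,5aR,6R,7S,9aR)-2,2,5a,7-tetramethyl-3,7-bis(triethylsilyloxy)decahydro-1-benzoxepin-6-yl]ethan-1-ol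
Product: 30 (3R,5aR,6R,7S,9aR)-6-(2-iodoethyl)-2,2,5a,7-tetramethyl-3,7-bis(triethylsilyloxy)decahydro-1-benzoxepine (fragment 1)
Conditions: I2, PPh3, imidazole, CH2Cl2, 0 °C → rt
Reagents that add atoms: iodine II
Why: Appel-type iodination of the primary alcohol through the alkoxyphosphonium ion (SN2 at C11).

**Fragment union and end game**

Step 23
Reactants: 30 (3R,5aR,6R,7S,9aR)-6-(2-iodoethyl)-2,2,5a,7-tetramethyl-3,7-bis(triethylsilyloxy)decahydro-1-benzoxepine; 17 (5R,6R,10R)-2,4,4,10-tetramethyl-10-(triethylsilyloxy)bicyclo[5.3.0]dec-1-en-3-one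
Product: 32 C3 carbinol adduct (C3 epimers; C1=C2 alkene; three triethylsilyl ethers), via alkyllithium 31 (not isolated)
Conditions: t-BuLi (2 equiv), Et2O/pentane, −78 °C; then 17, −78 → 0 °C; aq. NH4Cl
Reagents that add atoms: none
Why: Iodine–lithium exchange followed by 1,2-addition of the primary alkyllithium to the enone carbonyl, the normal behaviour of organolithiums toward 2,6,6-trisubstituted cycloalk-2-enones; C4 is quaternary, so no α-deprotonation can compete, and the new C3 carbinol centre is erased in step 24.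

Step 24
Reactants: 32 C3 carbinol adduct
Product: 33 10,18,21-tris-O-(triethylsilyl) ether of the target
Conditions: pyridinium chlorochromate [C5H5NH][CrO3Cl], 4 Å molecular sieves, CH2Cl2, rt
Reagents that add atoms: none
Why: Babler–Dauben oxidative 1,3-transposition: the tertiary allylic chromate ester rearranges by a [3,3] shift to the secondary C1 chromate, which hexavalent chromium oxidises to the C1 ketone, leaving the tetrasubstituted C2=C3 alkene of the target.

Step 25
Reactants: 33 10,18,21-tris-O-(triethylsilyl) ether of the target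
Product: 34 target CNP0397160.1
Conditions: HF·pyridine, THF/pyridine, 0 °C → rt
Reagents that add atoms: none
Why: Fluoride-mediated cleavage of the three silyl ethers under buffered conditions that do not dehydrate the tertiary alcohols or isomerise the enone.

**Compound list**

1 | 2-bromocyclopent-2-en-1-one | O=C1CCC=C1Br | starting material
2 | 6-bromo-1,4-dioxaspiro[4.4]non-6-ene | BrC1=CCCC12OCCO2 | intermediate
3 | 6-ethenyl-1,4-dioxaspiro[4.4]non-6-ene (ring A diene) | C=CC1=CCCC12OCCO2 | intermediate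
4 | methyl 4-methyl-3-oxopentanoate | COC(=O)CC(=O)C(C)C | starting material
5 | benzyl 4-methyl-3-oxopentanoate | O=C(CC(=O)C(C)C)OCc1ccccc1 | intermediate
6 | benzyl 2-diazo-4-methyl-3-oxopentanoate | [N-]=[N+]=C(C(=O)OCc1ccccc1)C(=O)C(C)C | intermediate
7 | benzyl 3-(tert-butyldimethylsilyloxy)-2-diazo-4-methylpent-3-enoate | [N-]=[N+]=C(C(=O)OCc1ccccc1)C(O[Si](C)(C)C(C)(C)C)=C(C)C | intermediate
8 | benzyl (1S,2R)-1-[1-(tert-butyldimethylsilyloxy)-2-methylprop-1-enyl]-2-(1,4-dioxaspiro[4.4]non-6-en-6-yl)cyclopropane-1-carboxylate (cis-divinylcyclopropane; not isolated) | O=C(OCc1ccccc1)[C@@]1(C(O[Si](C)(C)C(C)(C)C)=C(C)C)C[C@@H]1C1=CCCC12OCCO2 | intermediate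
9 | benzyl (5S)-3-(tert-butyldimethylsilyloxy)-10,10-(ethylenedioxy)-4,4-dimethylbicyclo[5.3.0]deca-2,6-diene-2-carboxylate (target locants) | O=C(OCc1ccccc1)C1=C(O[Si](C)(C)C(C)(C)C)C(C)(C)[C@@H]2CCC3(OCCO3)C2=CC1 | intermediate
10 | benzyl (5S)-4,4-dimethyl-3,10-dioxobicyclo[5.3.0]dec-6-ene-2-carboxylate (C2 epimers/enol) | O=C(OCc1ccccc1)C1C(=O)C(C)(C)[C@@H]2CCC(=O)C2=CC1 | intermediate
11 | benzyl (5S)-2,4,4-trimethyl-3,10-dioxobicyclo[5.3.0]dec-6-ene-2-carboxylate (C2 epimers) | O=C(OCc1ccccc1)C1(C)C(=O)C(C)(C)[C@@H]2CCC(=O)C2=CC1 | intermediate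
12 | (5R,6R)-2,4,4-trimethyl-3,10-dioxobicyclo[5.3.0]decane-2-carboxylic acid (cis-fused; not isolated) | OC(=O)C1(C)C(=O)C(C)(C)[C@@H]2CCC(=O)[C@@H]2CC1 | intermediate
13 | (5R,6R)-2,4,4-trimethylbicyclo[5.3.0]decane-3,10-dione (cis-fused; C2 epimers) | CC1C(=O)C(C)(C)[C@@H]2CCC(=O)[C@@H]2CC1 | intermediate
14 | (5R,6R)-2,4,4-trimethyl-10-methylidenebicyclo[5.3.0]decan-3-one | CC1C(=O)C(C)(C)[C@@H]2CCC(=C)[C@@H]2CC1 | intermediate
15 | (5R,6R,10R)-10-hydroxy-2,4,4,10-tetramethylbicyclo[5.3.0]decan-3-one | CC1C(=O)C(C)(C)[C@@H]2CC[C@@](C)(O)[C@@H]2CC1 | intermediate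
16 | (5R,6R,10R)-2,4,4,10-tetramethyl-3,10-bis(triethylsilyloxy)bicyclo[5.3.0]dec-2-ene | CC1=C(O[Si](CC)(CC)CC)C(C)(C)[C@@H]2CC[C@@](C)(O[Si](CC)(CC)CC)[C@@H]2CC1 | intermediate
17 | (5R,6R,10R)-2,4,4,10-tetramethyl-10-(triethylsilyloxy)bicyclo[5.3.0]dec-1-en-3-one (fragment 2) | O=C1C(C)(C)[C@@H]2CC[C@@](C)(O[Si](CC)(CC)CC)[C@@H]2CC=C1C | intermediate
18 | dimethyl (2-oxopropyl)phosphonate | COP(=O)(OC)CC(C)=O | starting material
19 | geranyl bromide, (2E)-1-bromo-3,7-dimethylocta-2,6-diene | CC(C)=CCC/C(C)=C/CBr | starting material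
20 | sodium lithium dianion of 18 (not isolated) | COP(=O)(OC)[CH-]C(=O)[CH2-].[Na+].[Li+] | intermediate
21 | dimethyl [(5E)-6,10-dimethyl-2-oxoundeca-5,9-dien-1-yl]phosphonate | COP(=O)(OC)CC(=O)CC/C=C(\C)CCC=C(C)C | intermediate
22 | (benzyloxy)acetaldehyde | O=CCOCc1ccccc1 | starting material
23 | (2E,7E)-1-(benzyloxy)-8,12-dimethyltrideca-2,7,11-trien-4-one | c1ccccc1COC/C=C/C(=O)CC/C=C(\C)CCC=C(C)C | intermediate
24 | (2E)-1-(benzyloxy)-6-[(2R,3R)-3-{2-[(2R)-3,3-dimethyloxiran-2-yl]ethyl}-3-methyloxiran-2-yl]hex-2-en-4-one | CC1(C)O[C@@H]1CC[C@@]1(C)O[C@@H]1CCC(=O)/C=C/COCc1ccccc1 | intermediate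
25 | triethyl{[(3Z)-1-(benzyloxy)-6-[(2R,3R)-3-{2-[(2R)-3,3-dimethyloxiran-2-yl]ethyl}-3-methyloxiran-2-yl]hex-3-en-4-yl]oxy}silane | CC1(C)O[C@@H]1CC[C@@]1(C)O[C@@H]1CC/C(O[Si](CC)(CC)CC)=C/CCOCc1ccccc1 | intermediate
26 | (3R,5aR,6R,9aR)-6-[2-(benzyloxy)ethyl]-2,2,5a-trimethyl-3-(triethylsilyloxy)octahydro-1-benzoxepin-7(2H)-one | c1ccccc1COCC[C@@H]1[C@@]2(C)CC[C@@H](O[Si](CC)(CC)CC)C(C)(C)O[C@@H]2CCC1=O | intermediate
27 | (3R,5aR,6R,7S,9aR)-6-[2-(benzyloxy)ethyl]-2,2,5a,7-tetramethyl-3-(triethylsilyloxy)decahydro-1-benzoxepin-7-ol | c1ccccc1COCC[C@@H]1[C@@]2(C)CC[C@@H](O[Si](CC)(CC)CC)C(C)(C)O[C@@H]2CC[C@]1(C)O | intermediate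
28 | (3R,5aR,6R,7S,9aR)-6-[2-(benzyloxy)ethyl]-2,2,5a,7-tetramethyl-3,7-bis(triethylsilyloxy)decahydro-1-benzoxepine | c1ccccc1COCC[C@@H]1[C@@]2(C)CC[C@@H](O[Si](CC)(CC)CC)C(C)(C)O[C@@H]2CC[C@]1(C)O[Si](CC)(CC)CC | intermediate
29 | 2-[(3R,5aR,6R,7S,9aR)-2,2,5a,7-tetramethyl-3,7-bis(triethylsilyloxy)decahydro-1-benzoxepin-6-yl]ethan-1-ol | OCC[C@@H]1[C@@]2(C)CC[C@@H](O[Si](CC)(CC)CC)C(C)(C)O[C@@H]2CC[C@]1(C)O[Si](CC)(CC)CC | intermediate
30 | (3R,5aR,6R,7S,9aR)-6-(2-iodoethyl)-2,2,5a,7-tetramethyl-3,7-bis(triethylsilyloxy)decahydro-1-benzoxepine (fragment 1) | ICC[C@@H]1[C@@]2(C)CC[C@@H](O[Si](CC)(CC)CC)C(C)(C)O[C@@H]2CC[C@]1(C)O[Si](CC)(CC)CC | intermediate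
31 | alkyllithium derived from 30 (not isolated) | [Li]CC[C@@H]1[C@@]2(C)CC[C@@H](O[Si](CC)(CC)CC)C(C)(C)O[C@@H]2CC[C@]1(C)O[Si](CC)(CC)CC | intermediate
32 | C3 carbinol adduct: tris(triethylsilyl) ether with C1=C2 alkene and C3–OH (C3 epimers) | OC1(CC[C@@H]2[C@@]3(C)CC[C@@H](O[Si](CC)(CC)CC)C(C)(C)O[C@@H]3CC[C@]2(C)O[Si](CC)(CC)CC)C(C)(C)[C@@H]2CC[C@@](C)(O[Si](CC)(CC)CC)[C@@H]2CC=C1C | intermediate
33 | 10,18,21-tris-O-(triethylsilyl) ether of the target | CC1=C(CC[C@@H]2[C@@]3(C)CC[C@@H](O[Si](CC)(CC)CC)C(C)(C)O[C@@H]3CC[C@]2(C)O[Si](CC)(CC)CC)C(C)(C)[C@@H]2CC[C@@](C)(O[Si](CC)(CC)CC)[C@@H]2CC1=O | intermediate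
34 | target CNP0397160.1, (5R,6R,10R,13R,14R,15R,18S,21R) in the locants of the overview | CC1=C(CC[C@@H]2[C@@]3(C)CC[C@@H](O)C(C)(C)O[C@@H]3CC[C@]2(C)O)C(C)(C)[C@@H]2CC[C@@](C)(O)[C@@H]2CC1=O | target

**Step count and risks**

Total step count: 25. Longest linear sequence: 14 steps (steps 3–13 and 23–25, from methyl 4-methyl-3-oxopentanoate).

Steps most likely to fail:

1. Step 6 (key step). The Cope rearrangement may stall because one methyl group of the dimethylvinyl terminus must turn inward in the boat transition state, or the hindered carbenoid may cyclopropanate slowly and with eroded enantiocontrol. Fallback: the gem-dimethyl group is introduced after ring B is closed. The fallback sets out from diene 3. Commercial benzyl acetoacetate is converted by diazo transfer into benzyl 2-diazo-3-oxobutanoate F1 and by TBSOTf/Et3N into benzyl 3-(tert-butyldimethylsilyloxy)-2-diazobut-3-enoate F2. Its Rh2(R-PTAD)4-catalysed reaction with 3 (terminus unsubstituted, Cope step fast) gives, through the cis-divinylcyclopropane F3, the C4-unsubstituted cycloheptadiene F4. TBAF frees the ketal-protected β-keto ester F5. Two successive γ-methylations at C4 (NaH, n-BuLi, then MeI, each time) give the C4-monomethyl β-keto ester F6 and the C4-gem-dimethyl β-keto ester F7. Aqueous HCl then removes the ketal, and the route is rejoined at 10.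

2. Step 18. The bicyclic epoxonium ion may lose a proton or be captured by triflate before the C–C bond forms, or the non-stabilised enol silane may be cleaved prematurely. Fallback: a stabilised, regiochemically unambiguous enol terminates the cascade, and the side chain is attached afterwards. The fallback sets out from β-ketophosphonate 21. Shi epoxidation with the same ketone catalyst gives the diepoxy β-ketophosphonate F8. TESOTf (2.2 equiv)/2,6-di-tert-butyl-4-methylpyridine first converts it in the flask into the triethylsilyl enol ether F9 and then promotes the same epoxonium cascade to give the bicyclic β-ketophosphonate F10. Horner–Wadsworth–Emmons reaction with aldehyde 22 (LiCl, i-Pr2NEt, MeCN) gives the exocyclic enone F11. Conjugate reduction with [(Ph3P)CuH]6 and equilibration of C13 (DBU) rejoin the route at 26.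

3. Step 11. Capture of the planar tertiary C10 radical by O2 may show poor facial selectivity, or the alkene may simply be reduced. Fallback: a two-electron sequence whose facial selectivity is set in an epoxidation. The fallback sets out from 14. Dimethyldioxirane epoxidises the exocyclic alkene on the convex face to give spiro-epoxide F12. LiAlH4 opens the epoxide at its CH2 terminus and reduces the C3 ketone, giving diol F13. Oxidation of the secondary alcohol with DMP (1,1,1-triacetoxy-1,1-dihydro-1,2-benziodoxol-3(1H)-one) rejoins the route at 15.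

**Further compounds**

F1 | step 6 | benzyl 2-diazo-3-oxobutanoate | CC(=O)C(=[N+]=[N-])C(=O)OCc1ccccc1
F2 | step 6 | benzyl 3-(tert-butyldimethylsilyloxy)-2-diazobut-3-enoate | C=C(O[Si](C)(C)C(C)(C)C)C(=[N+]=[N-])C(=O)OCc1ccccc1
F3 | step 6 | benzyl (1S,2R)-1-[1-(tert-butyldimethylsilyloxy)ethenyl]-2-(1,4-dioxaspiro[4.4]non-6-en-6-yl)cyclopropane-1-carboxylate | O=C(OCc1ccccc1)[C@@]1(C(=C)O[Si](C)(C)C(C)(C)C)C[C@@H]1C1=CCCC12OCCO2
F4 | step 6 | benzyl 3-(tert-butyldimethylsilyloxy)-10,10-(ethylenedioxy)bicyclo[5.3.0]deca-2,6-diene-2-carboxylate (C4 unsubstituted; C5 as in 9) | O=C(OCc1ccccc1)C1=C(O[Si](C)(C)C(C)(C)C)C[C@@H]2CCC3(OCCO3)C2=CC1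
F5 | step 6 | benzyl 10,10-(ethylenedioxy)-3-oxobicyclo[5.3.0]dec-6-ene-2-carboxylate | O=C(OCc1ccccc1)C1C(=O)C[C@@H]2CCC3(OCCO3)C2=CC1
F6 | step 6 | benzyl 10,10-(ethylenedioxy)-4-methyl-3-oxobicyclo[5.3.0]dec-6-ene-2-carboxylate | O=C(OCc1ccccc1)C1C(=O)C(C)[C@@H]2CCC3(OCCO3)C2=CC1
F7 | step 6 | benzyl 10,10-(ethylenedioxy)-4,4-dimethyl-3-oxobicyclo[5.3.0]dec-6-ene-2-carboxylate | O=C(OCc1ccccc1)C1C(=O)C(C)(C)[C@@H]2CCC3(OCCO3)C2=CC1
F8 | step 18 | dimethyl {4-[(2R,3R)-3-{2-[(2R)-3,3-dimethyloxiran-2-yl]ethyl}-3-methyloxiran-2-yl]-2-oxobutyl}phosphonate | CC1(C)O[C@@H]1CC[C@@]1(C)O[C@@H]1CCC(=O)CP(=O)(OC)OC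
F9 | step 18 | triethylsilyl enol ether of F8 (silyloxy on the former ketone carbon, C=C toward phosphorus) | CC1(C)O[C@@H]1CC[C@@]1(C)O[C@@H]1CCC(O[Si](CC)(CC)CC)=CP(=O)(OC)OC
F10 | step 18 | dimethyl [(3R,5aS,9aR)-2,2,5a-trimethyl-7-oxo-3-(triethylsilyloxy)decahydro-1-benzoxepin-6-yl]phosphonate (C6 epimers) | COP(=O)(OC)C1[C@@]2(C)CC[C@@H](O[Si](CC)(CC)CC)C(C)(C)O[C@@H]2CCC1=O
F11 | step 18 | (3R,5aR,9aR)-6-[2-(benzyloxy)ethylidene]-2,2,5a-trimethyl-3-(triethylsilyloxy)octahydro-1-benzoxepin-7(2H)-one | c1ccccc1COCC=C1[C@@]2(C)CC[C@@H](O[Si](CC)(CC)CC)C(C)(C)O[C@@H]2CCC1=O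
F12 | step 11 | spiro-epoxide of 14 at C10 (oxygen on the convex face) | CC1C(=O)C(C)(C)[C@@H]2CC[C@@]3(OC3)[C@@H]2CC1
F13 | step 11 | (5R,6R,10R)-2,4,4,10-tetramethylbicyclo[5.3.0]decane-3,10-diol (C2, C3 epimers) | CC1C(O)C(C)(C)[C@@H]2CC[C@@](C)(O)[C@@H]2CC1
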